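**Retrosynthetic overview**
1. The last step joins fragment A (lactone α-hydroxy dimethyl acetal) and fragment B ((E)-alkenylboronic acid diacetate) by a new hydroxyl-directed "oxa-Petasis" alkenylation. It forms C7–C8, sets the C7 methoxy stereocentre and leaves the C6 hydroxyl free.
2. Fragment A: the dihydropyranone is closed by acrylate ring-closing metathesis; C5 comes from a matched asymmetric allylboration; C6 comes from (S)-glyceraldehyde acetonide.
3. Fragment B: the C10/C11 diacetate comes from an L-threonine-derived dioxolane ester, via one-pot reduction/alkyne homologation and E-selective hydroboration.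
4. Ring order: the only ring (the six-membered lactone) is closed in fragment A before the coupling.

Assumption: chain numbering C1 (lactone C=O) to C12 (CH3) is used, the target being 5S,6S,7R,8E,10R,11R; Roush's tartrate allylboronate and the Ohira–Bestmann reagent are treated as reagents, not numbered compounds.

**Route**

Step 1
Reactants: 1 (S)-2,2-dimethyl-1,3-dioxolane-4-carbaldehyde
Product: 2 (S)-3,3-dimethoxypropane-1,2-diol
Conditions: MeOH (0.2 M), p-TsOH·H2O (2 mol %), 40 °C; NaHCO3, concentrate (repeat once)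
Reagents that add atoms: methanol, CO
Why: Acid-catalysed transacetalisation in excess methanol turns the aldehyde into its dimethyl acetal while the water released hydrolyses the isopropylidene group (acetone is stripped off); the C6 stereocentre comes unchanged from the chiral pool.

Step 2
Reactants: 2 (S)-3,3-dimethoxypropane-1,2-diol
Product: 3 (S)-1,1-dimethoxy-2,3-bis[(triethylsilyl)oxy]propane
Conditions: Et3SiCl (2.4 equiv), imidazole (5 equiv), CH2Cl2, 0 °C → rt
Reagents that add atoms: chlorotriethylsilane, CC[Si](CC)(CC)Cl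
Why: Standard imidazole-promoted bis-silylation of a diol; no stereocentre is affected.

Step 3
Reactants: 3 (S)-1,1-dimethoxy-2,3-bis[(triethylsilyl)oxy]propane
Product: 4 (S)-3,3-dimethoxy-2-[(triethylsilyl)oxy]propanal
Conditions: (COCl)2 (4 equiv), DMSO (8 equiv), CH2Cl2, −78 → −40 °C; Et3N (12 equiv), −78 → 0 °C; used crude
Reagents that add atoms: none
Why: Selective Swern oxidative desilylation: the chlorodimethylsulfonium salt cleaves and oxidises the unhindered primary triethylsilyl ether much faster than the secondary one, and the acetal and the C6 centre survive at low temperature.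

Step 4
Reactants: 4 (S)-3,3-dimethoxy-2-[(triethylsilyl)oxy]propanal
Product: 5 (2S,3S)-1,1-dimethoxy-2-[(triethylsilyl)oxy]hex-5-en-3-ol
Conditions: Roush (R,R)-tartrate allylboronate (1.5 equiv), 4 Å MS, PhMe, −78 °C; then aq NaHCO3
Reagents that add atoms: diisopropyl (4R,5R)-2-allyl-1,3,2-dioxaborolane-4,5-dicarboxylate, C=CCB1O[C@H]([C@@H](O1)C(=O)OC(C)C)C(=O)OC(C)C
Why: Roush asymmetric allylboration through a closed chair transition state: the (R,R)-reagent attacks the si face, which matches the Felkin/Cornforth preference of the α-silyloxy aldehyde, so C5 is set S, anti to the C6 oxygen.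

Step 5
Reactants: 5 (2S,3S)-1,1-dimethoxy-2-[(triethylsilyl)oxy]hex-5-en-3-ol
Product: 6 (2S,3S)-1,1-dimethoxy-2-[(triethylsilyl)oxy]hex-5-en-3-yl prop-2-enoate
Conditions: CH2=CHCOCl (1.5 equiv), i-Pr2NEt (3 equiv), DMAP (10 mol %), CH2Cl2, −20 → 0 °C
Reagents that add atoms: acryloyl chloride, C=CC(=O)Cl
Why: DMAP-catalysed acylation of the only free hydroxyl puts the C1–C3 acrylate unit on O5 without touching a stereocentre.

Step 6
Reactants: 6 (2S,3S)-1,1-dimethoxy-2-[(triethylsilyl)oxy]hex-5-en-3-yl prop-2-enoate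
Product: 7 (S)-6-{(S)-2,2-dimethoxy-1-[(triethylsilyl)oxy]ethyl}-5,6-dihydro-2H-pyran-2-one
Conditions: second-generation Grubbs catalyst (H2IMes)(PCy3)Cl2Ru=CHPh (5 mol %), CH2Cl2 (5 mM), 40 °C
Reagents that add atoms: none
Why: Ring-closing metathesis of the acrylate with the terminal allyl alkene closes the six-membered α,β-unsaturated δ-lactone (cis alkene enforced by the ring) with loss of ethylene.

Step 7
Reactants: 7 (S)-6-{(S)-2,2-dimethoxy-1-[(triethylsilyl)oxy]ethyl}-5,6-dihydro-2H-pyran-2-one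
Product: 8 (S)-6-[(S)-1-hydroxy-2,2-dimethoxyethyl]-5,6-dihydro-2H-pyran-2-one
Conditions: HF·pyridine, pyridine, THF, 0 °C → rt
Reagents that add atoms: none
Why: Fluoride-mediated desilylation frees the C6 hydroxyl under buffered, non-basic conditions that leave the lactone and the dimethyl acetal intact.

Step 8
Reactants: 9 methyl (4S,5R)-2,2,5-trimethyl-1,3-dioxolane-4-carboxylate
Product: 11 (4R,5R)-4-ethynyl-2,2,5-trimethyl-1,3-dioxolane, via dioxolane aldehyde 10 (not isolated)
Conditions: i-Bu2AlH (1.1 equiv), CH2Cl2, −78 °C; then MeOH, dimethyl (1-diazo-2-oxopropyl)phosphonate (1.5 equiv), K2CO3 (3 equiv), −78 °C → rt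
Reagents that add atoms: dimethyl (1-diazo-2-oxopropyl)phosphonate, CC(=O)C(=[N+]=[N-])P(=O)(OC)OC
Why: Partial ester reduction to the aldehyde followed in the same flask by Ohira–Bestmann (Seyferth–Gilbert) homologation gives the terminal alkyne; the trans-dioxolane aldehyde is the favoured epimer, so C10 and C11 (from L-threonine) are kept.

Step 9
Reactants: 11 (4R,5R)-4-ethynyl-2,2,5-trimethyl-1,3-dioxolane
Product: 13 (3R,4R)-pent-1-yne-3,4-diyl diacetate, via alkyne diol 12 (not isolated)
Conditions: p-TsOH·H2O (5 mol %), MeOH, rt; NaHCO3, concentrate; then Ac2O (3 equiv), pyridine, DMAP (5 mol %), CH2Cl2, 0 °C → rt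
Reagents that add atoms: acetic anhydride, CC(=O)OC(C)=O
Why: Acid-catalysed methanolysis of the acetonide and DMAP-catalysed acetylation of the volatile diol without isolation install both acetates of the target; no C–O bond at C10 or C11 is broken.

Step 10
Reactants: 13 (3R,4R)-pent-1-yne-3,4-diyl diacetate
Product: 15 [(1E,3R,4R)-3,4-diacetoxypent-1-en-1-yl]boronic acid, via catechol boronate 14 (not isolated)
Conditions: catecholborane (1.3 equiv), Cy2BH (10 mol %), THF, rt; then H2O, rt
Reagents that add atoms: catecholborane, [H]B1Oc2ccccc2O1; water, O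
Why: Dialkylborane-catalysed syn hydroboration of the terminal alkyne puts boron on the terminal carbon and gives only the E-alkenyl boronate, which water hydrolyses to the boronic acid; acetates and stereocentres are untouched.

Step 11
Reactants: 8 (S)-6-[(S)-1-hydroxy-2,2-dimethoxyethyl]-5,6-dihydro-2H-pyran-2-one; 15 [(1E,3R,4R)-3,4-diacetoxypent-1-en-1-yl]boronic acid (1.5 equiv)
Product: 16 (S)-6-[(1S,2R,3E,5R,6R)-5,6-diacetoxy-1-hydroxy-2-methoxyhept-3-en-1-yl]-5,6-dihydro-2H-pyran-2-one
Conditions: (PhO)2P(O)OH (10 mol %), 4 Å MS, (CF3)2CHOH/CH2Cl2 (4:1, 0.1 M), rt → 40 °C; pH 7 buffer work-up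
Reagents that add atoms: none
Why: Proposed new method: hydroxyl-directed oxa-Petasis alkenylation of an α-hydroxy dimethyl acetal. The boronic acid esterifies the C6 hydroxyl, and the phosphoric acid in the ionising solvent expels one methoxy group to give the (E)-oxocarbenium ion while the tethered boron becomes a tetracoordinate boronate. The alkenyl group then migrates intramolecularly, with retention of E geometry, through a five-membered transition state to the oxocarbenium face syn to the C6–O–B bond (C5 substituent turned away from the oxonium oxygen), forming C7–C8 and giving the 6,7-anti (7R) methyl ether with C6–OH free after B–O hydrolysis. The closest known reactions are the Petasis borono-Mannich reaction of α-hydroxy aldehydes (anti amino alcohols via the same boronate delivery) and acid-promoted additions of alkenylboron reagents to acetal-derived oxocarbenium ions.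

**Compound list**
1 | (S)-2,2-dimethyl-1,3-dioxolane-4-carbaldehyde | O=C[C@@H]1COC(C)(C)O1 | starting material
2 | (S)-3,3-dimethoxypropane-1,2-diol | COC(OC)[C@@H](O)CO | intermediate
3 | (S)-1,1-dimethoxy-2,3-bis[(triethylsilyl)oxy]propane | COC(OC)[C@@H](O[Si](CC)(CC)CC)CO[Si](CC)(CC)CC | intermediate
4 | (S)-3,3-dimethoxy-2-[(triethylsilyl)oxy]propanal | COC(OC)[C@@H](O[Si](CC)(CC)CC)C=O | intermediate
5 | (2S,3S)-1,1-dimethoxy-2-[(triethylsilyl)oxy]hex-5-en-3-ol | COC(OC)[C@@H](O[Si](CC)(CC)CC)[C@@H](O)CC=C | intermediate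
6 | (2S,3S)-1,1-dimethoxy-2-[(triethylsilyl)oxy]hex-5-en-3-yl prop-2-enoate | COC(OC)[C@@H](O[Si](CC)(CC)CC)[C@@H](OC(=O)C=C)CC=C | intermediate
7 | (S)-6-{(S)-2,2-dimethoxy-1-[(triethylsilyl)oxy]ethyl}-5,6-dihydro-2H-pyran-2-one | COC(OC)[C@@H](O[Si](CC)(CC)CC)[C@@H]1CC=CC(=O)O1 | intermediate
8 | (S)-6-[(S)-1-hydroxy-2,2-dimethoxyethyl]-5,6-dihydro-2H-pyran-2-one (fragment A) | COC(OC)[C@@H](O)[C@@H]1CC=CC(=O)O1 | intermediate
9 | methyl (4S,5R)-2,2,5-trimethyl-1,3-dioxolane-4-carboxylate | COC(=O)[C@H]1OC(C)(C)O[C@@H]1C | starting material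
10 | (4S,5R)-2,2,5-trimethyl-1,3-dioxolane-4-carbaldehyde | O=C[C@H]1OC(C)(C)O[C@@H]1C | intermediate (not isolated)
11 | (4R,5R)-4-ethynyl-2,2,5-trimethyl-1,3-dioxolane | C#C[C@H]1OC(C)(C)O[C@@H]1C | intermediate
12 | (3R,4R)-pent-1-yne-3,4-diol | C#C[C@@H](O)[C@@H](C)O | intermediate (not isolated)
13 | (3R,4R)-pent-1-yne-3,4-diyl diacetate | C#C[C@@H](OC(C)=O)[C@@H](C)OC(C)=O | intermediate
14 | (3R,4R,E)-1-(1,3,2-benzodioxaborol-2-yl)pent-1-ene-3,4-diyl diacetate | O1c2ccccc2OB1/C=C/[C@@H](OC(C)=O)[C@@H](C)OC(C)=O | intermediate (not isolated)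
15 | [(1E,3R,4R)-3,4-diacetoxypent-1-en-1-yl]boronic acid (fragment B) | OB(O)/C=C/[C@@H](OC(C)=O)[C@@H](C)OC(C)=O | intermediate
16 | (S)-6-[(1S,2R,3E,5R,6R)-5,6-diacetoxy-1-hydroxy-2-methoxyhept-3-en-1-yl]-5,6-dihydro-2H-pyran-2-one | CO[C@H](/C=C/[C@@H](OC(C)=O)[C@@H](C)OC(C)=O)[C@@H](O)[C@@H]1CC=CC(=O)O1 | target

**Step count and risks**
Total steps: 11. Longest linear sequence: 8 (steps 1–7, then step 11).

Three steps most likely to fail:

1. Step 11 (the proposed new method). The acyclic oxocarbenium ion may form too slowly, the alkenylboronic acid (made less electron-rich by its allylic acetate) may protodeborate before it migrates, and the anti preference may be weaker than in the amine version. The fallback uses known chemistry, sets out from 8 and 15 and comes back at 16. Compound 8 is silylated (TBSOTf, 2,6-lutidine) to (S)-6-{(S)-1-[(tert-butyldimethylsilyl)oxy]-2,2-dimethoxyethyl}-5,6-dihydro-2H-pyran-2-one F1. Its acetal is opened with Et3SiOTf/2,4,6-collidine and then water to (S)-2-[(tert-butyldimethylsilyl)oxy]-2-[(S)-6-oxo-3,6-dihydro-2H-pyran-2-yl]acetaldehyde F2. In parallel, 15 is converted with N-iodosuccinimide in MeCN into (3R,4R,E)-1-iodopent-1-ene-3,4-diyl diacetate F3. Nozaki–Hiyama–Kishi coupling of F2 with F3 (CrCl2, NiCl2 cat., DMSO) gives mainly the Felkin (6,7-anti) alcohol (S)-6-[(1R,2R,3E,5R,6R)-5,6-diacetoxy-1-[(tert-butyldimethylsilyl)oxy]-2-hydroxyhept-3-en-1-yl]-5,6-dihydro-2H-pyran-2-one F4, and the minor C7 epimer is removed by chromatography. F4 is O-methylated under non-basic conditions (Me3OBF4, 1,8-bis(dimethylamino)naphthalene) to (S)-6-[(1S,2R,3E,5R,6R)-5,6-diacetoxy-1-[(tert-butyldimethylsilyl)oxy]-2-methoxyhept-3-en-1-yl]-5,6-dihydro-2H-pyran-2-one F5, and HF·pyridine then gives 16.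

2. Step 3 (selective Swern oxidation of the primary silyl ether). The risks are incomplete primary/secondary discrimination and epimerisation of the α-silyloxy aldehyde. The fallback sets out from 3 and comes back at 4: selective methanolysis of the primary silyl ether (PPTS, MeOH/CH2Cl2, −10 °C) gives (S)-3,3-dimethoxy-2-[(triethylsilyl)oxy]propan-1-ol F6, which is oxidised with Dess–Martin periodinane buffered with NaHCO3 to 4.

3. Step 10 (hydroboration to the free boronic acid). The boronic acid is hard to purify and may carry catechol or boroxine. The fallback sets out from 13 and comes back at 15: hydroboration with pinacolborane catalysed by Cp2Zr(H)Cl (10 mol %, Et3N, 60 °C) gives the chromatographable (3R,4R,E)-1-(4,4,5,5-tetramethyl-1,3,2-dioxaborolan-2-yl)pent-1-ene-3,4-diyl diacetate F7, whose pinacol group is cleaved with NaIO4/NH4OAc in acetone–water to give 15.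

**Further compounds**
F1 | step 11 | (S)-6-{(S)-1-[(tert-butyldimethylsilyl)oxy]-2,2-dimethoxyethyl}-5,6-dihydro-2H-pyran-2-one | COC(OC)[C@@H](O[Si](C)(C)C(C)(C)C)[C@@H]1CC=CC(=O)O1
F2 | step 11 | (S)-2-[(tert-butyldimethylsilyl)oxy]-2-[(S)-6-oxo-3,6-dihydro-2H-pyran-2-yl]acetaldehyde | O=C[C@@H](O[Si](C)(C)C(C)(C)C)[C@@H]1CC=CC(=O)O1
F3 | step 11 | (3R,4R,E)-1-iodopent-1-ene-3,4-diyl diacetate | I/C=C/[C@@H](OC(C)=O)[C@@H](C)OC(C)=O
F4 | step 11 | (S)-6-[(1R,2R,3E,5R,6R)-5,6-diacetoxy-1-[(tert-butyldimethylsilyl)oxy]-2-hydroxyhept-3-en-1-yl]-5,6-dihydro-2H-pyran-2-one | O[C@H](/C=C/[C@@H](OC(C)=O)[C@@H](C)OC(C)=O)[C@@H](O[Si](C)(C)C(C)(C)C)[C@@H]1CC=CC(=O)O1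
F5 | step 11 | (S)-6-[(1S,2R,3E,5R,6R)-5,6-diacetoxy-1-[(tert-butyldimethylsilyl)oxy]-2-methoxyhept-3-en-1-yl]-5,6-dihydro-2H-pyran-2-one | CO[C@H](/C=C/[C@@H](OC(C)=O)[C@@H](C)OC(C)=O)[C@@H](O[Si](C)(C)C(C)(C)C)[C@@H]1CC=CC(=O)O1
F6 | step 3 | (S)-3,3-dimethoxy-2-[(triethylsilyl)oxy]propan-1-ol | COC(OC)[C@@H](O[Si](CC)(CC)CC)CO
F7 | step 10 | (3R,4R,E)-1-(4,4,5,5-tetramethyl-1,3,2-dioxaborolan-2-yl)pent-1-ene-3,4-diyl diacetate | CC1(C)OB(OC1(C)C)/C=C/[C@@H](OC(C)=O)[C@@H](C)OC(C)=O
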